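**Plan**

- Atom labels: C7 and C7' are the two aryl-bearing ring carbons, C8 the hydroxylated ring-fusion carbon, C8' the other ring-fusion carbon, C9 and C9' the OCH2 carbons on C8 and C8'.
- Retrosynthesis: both benzylic ether bonds of the 3,7-dioxabicyclo[3.3.0]octane (C7–O–C9' and C7'–O–C9) are cut together to give an acyclic (2S,3S)-triol. This is possible because C7 and C7' are each benzylic and para to a free syringyl hydroxyl, so each C–O bond can be made from a CH2 group through a p-quinone methide, and only C8 and C8' need to be carried as stereocentres.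
- The triol is then cut at C8–C7 (enolate benzylation) and C8–O (enolate hydroxylation) back to an (R)-β-benzyl-γ-butyrolactone, which comes from a Stobbe half-ester of O-benzylsyringaldehyde and dimethyl succinate.
- Forward order: Stobbe condensation, asymmetric hydrogenation, a temporary butyrolactone (the only ring for most of the route), hydroxylation, O-benzylation, C-benzylation, reductive ring opening, debenzylation, then both tetrahydrofuran rings closed in the last flask.
- Stereochemistry: C8' from the chiral rhodium catalyst; C8 from alkylation anti to the C8' benzyl group; C7 and C7' under substrate control in the double closure, each aryl group going exo.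

Key step: step 12

Assumption: the (S,S) hand of Et-DuPHOS is taken to deliver the (R)-succinate in step 3, following the sense established for itaconate half-esters; all later descriptors follow from that centre.

**Route**

Step 1
Reactants: 1 syringaldehyde (4-hydroxy-3,5-dimethoxybenzaldehyde)
Product: 2 4-(benzyloxy)-3,5-dimethoxybenzaldehyde
Conditions: BnBr, K2CO3, DMF, 60 °C
Reagents that add atoms: benzyl bromide, BrCc1ccccc1
Why: Williamson etherification of the acidic, doubly ortho-substituted phenoxide with a reactive benzylic halide should proceed cleanly and leaves the aldehyde free for the two later carbon–carbon bond formations.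

Step 2
Reactants: 2 4-(benzyloxy)-3,5-dimethoxybenzaldehyde; 3 dimethyl succinate
Product: 5 (E)-4-[4-(benzyloxy)-3,5-dimethoxyphenyl]-3-(methoxycarbonyl)but-3-enoic acid, via paraconate lactone 4 (not isolated)
Conditions: NaOMe, MeOH, reflux; then aq HCl
Reagents that add atoms: none
Why: Stobbe condensation, in which the succinate enolate adds to the aldehyde, the aldolate lactonises onto the distal ester to give 4 and methoxide-induced E1cB opening of that lactone delivers the conjugated (E)-ester with the free acid on the CH2 arm, so that the two carboxyl groups emerge differentiated.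

Step 3
Reactants: 5 (E)-4-[4-(benzyloxy)-3,5-dimethoxyphenyl]-3-(methoxycarbonyl)but-3-enoic acid
Product: 6 (R)-4-[4-(benzyloxy)-3,5-dimethoxyphenyl]-3-(methoxycarbonyl)butanoic acid
Conditions: H2 (6 bar), [Rh(cod)((S,S)-Et-DuPHOS)]BF4 (0.5 mol %), NaOMe (10 mol %), MeOH, 25 °C
Reagents that add atoms: none
Why: Rhodium–bisphosphine asymmetric hydrogenation of an itaconate-type half-ester, in which carboxylate and alkene bind the metal as a chelate and the C2-symmetric bis(phospholane) admits hydrogen to one enantioface only, should set C8' as the (R) centre while the benzyl ether is inert to this catalyst.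

Step 4
Reactants: 6 (R)-4-[4-(benzyloxy)-3,5-dimethoxyphenyl]-3-(methoxycarbonyl)butanoic acid
Product: 8 (R)-4-[4-(benzyloxy)-3,5-dimethoxybenzyl]dihydrofuran-2(3H)-one, via hydroxy acid 7 (not isolated)
Conditions: KOH (1 equiv), EtOH; CaCl2, NaBH4, EtOH, 0 °C to rt; then 3 M HCl, rt
Reagents that add atoms: none
Why: Chemoselective ester reduction followed by lactonisation, in which calcium borohydride formed in the flask reduces the methyl ester but not the potassium carboxylate and acidification closes the γ-lactone of 7 without touching the C8' stereocentre.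

Step 5
Reactants: 8 (R)-4-[4-(benzyloxy)-3,5-dimethoxybenzyl]dihydrofuran-2(3H)-one
Product: 9 (3R,4S)-4-[4-(benzyloxy)-3,5-dimethoxybenzyl]-3-hydroxydihydrofuran-2(3H)-one
Conditions: NaN(SiMe3)2, THF, −78 °C; 2-(phenylsulfonyl)-3-phenyloxaziridine, −78 °C; aq NH4Cl
Reagents that add atoms: 2-(phenylsulfonyl)-3-phenyloxaziridine, O=S(=O)(c1ccccc1)N1OC1c1ccccc1
Why: Enolate hydroxylation with an N-sulfonyloxaziridine should transfer oxygen to the sodium enolate on the face away from the C4 benzyl group and give the trans hydroxy lactone, although this carbinol centre is flattened again in step 9 and its configuration is of no consequence.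

Step 6
Reactants: 9 (3R,4S)-4-[4-(benzyloxy)-3,5-dimethoxybenzyl]-3-hydroxydihydrofuran-2(3H)-one
Product: 10 (3R,4S)-3-(benzyloxy)-4-[4-(benzyloxy)-3,5-dimethoxybenzyl]dihydrofuran-2(3H)-one
Conditions: BnBr, Ag2O, 4 Å MS, CH2Cl2, rt, dark
Reagents that add atoms: benzyl bromide, BrCc1ccccc1
Why: Silver-oxide-promoted O-benzylation works under non-basic conditions that neither open nor enolise the lactone, and it turns the hydroxyl into an ether that permits a plain mono-enolate alkylation in step 9 and leaves together with the aryl benzyl ethers in step 11.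

Step 7
Reactants: 2 4-(benzyloxy)-3,5-dimethoxybenzaldehyde
Product: 11 [4-(benzyloxy)-3,5-dimethoxyphenyl]methanol
Conditions: NaBH4, MeOH, 0 °C
Reagents that add atoms: none
Why: Borohydride reduction of an aromatic aldehyde to the benzylic alcohol is fast and touches nothing else in the molecule.

Step 8
Reactants: 11 [4-(benzyloxy)-3,5-dimethoxyphenyl]methanol
Product: 12 4-(benzyloxy)-3,5-dimethoxybenzyl bromide
Conditions: PBr3, CH2Cl2, 0 °C
Reagents that add atoms: phosphorus tribromide, BrP(Br)Br
Why: Activation of the alcohol as a phosphite ester and SN2 displacement by bromide should give the electron-rich benzylic bromide, which is used soon after it is made to avoid self-condensation.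

Step 9
Reactants: 10 (3R,4S)-3-(benzyloxy)-4-[4-(benzyloxy)-3,5-dimethoxybenzyl]dihydrofuran-2(3H)-one; 12 4-(benzyloxy)-3,5-dimethoxybenzyl bromide
Product: 13 (3S,4S)-3-(benzyloxy)-3,4-bis[4-(benzyloxy)-3,5-dimethoxybenzyl]dihydrofuran-2(3H)-one
Conditions: LiN(iPr)2, THF, −78 °C; then 12, DMPU, −78 to −30 °C
Reagents that add atoms: none
Why: C-alkylation of the α-alkoxy lactone lithium enolate with a reactive benzylic bromide, which should enter the planar enolate on the face opposite the C4 benzyl group and so set the fully substituted C8 with the two benzyl groups trans and the ether oxygen cis to the C8' benzyl group, as the cis ring fusion of the target requires.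

Step 10
Reactants: 13 (3S,4S)-3-(benzyloxy)-3,4-bis[4-(benzyloxy)-3,5-dimethoxybenzyl]dihydrofuran-2(3H)-one
Product: 14 (2S,3S)-2-(benzyloxy)-2,3-bis[4-(benzyloxy)-3,5-dimethoxybenzyl]butane-1,4-diol
Conditions: LiAlH4, THF, 0 °C to rt; then Na2SO4·10H2O
Reagents that add atoms: none
Why: Hydride reduction of the lactone to the 1,4-diol opens the temporary ring and frees the C9 and C9' hydroxyls without affecting the ethers or either stereocentre.

Step 11
Reactants: 14 (2S,3S)-2-(benzyloxy)-2,3-bis[4-(benzyloxy)-3,5-dimethoxybenzyl]butane-1,4-diol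
Product: 15 (2S,3S)-2,3-bis(4-hydroxy-3,5-dimethoxybenzyl)butane-1,2,4-triol
Conditions: H2 (1 atm), Pd(OH)2/C, EtOH/EtOAc, rt
Reagents that add atoms: none
Why: Catalytic hydrogenolysis should cleave the two aryl benzyl ethers and the tertiary alkyl benzyl ether at their O–CH2Ph bonds, while the ArCH2–C bonds, which carry no heteroatom, and the alcohols are not touched.

Step 12
Reactants: 15 (2S,3S)-2,3-bis(4-hydroxy-3,5-dimethoxybenzyl)butane-1,2,4-triol
Product: 19 8-hydroxysyringaresinol, via quinone methide 16 (not isolated), via tetrahydrofuran mono-ether 17 (not isolated), via quinone methide 18 (not isolated)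
Conditions: DDQ (2.05 equiv, slow addition), NaHCO3, 4 Å MS, CH2Cl2/1,4-dioxane, 0 °C to rt
Reagents that add atoms: none
Why: Proposed new method: DDQ should take a hydride from each benzylic CH2 that lies para to a free 2,6-dimethoxyphenol, giving the p-quinone methides 16 and 18 in turn, and each methide carbon is captured by the primary hydroxyl four atoms away in an intramolecular oxa-Michael (1,6-) addition that restores the aromatic ring. The closest known reaction type is the quinone-mediated oxidative cyclisation of one p-hydroxybenzyl group onto a γ-hydroxyl that converts dibenzylbutanediol lignans into 7,9'-epoxylignans, and the untested part is two such events in one flask on a substrate with a tertiary alcohol, ending in a bicycle. Ring A (O, C9, C8, C8', C7') and ring B (O, C9', C8', C8, C7) both close in the 5-exo-trig mode, drawn here with ring A first although the reverse order meets at the same product. C7' is controlled by C8', the aryl group settling trans to the C9' hydroxymethyl group on the neighbouring carbon, and C7 is controlled by C8 and the already closed ring A, the aryl group taking the convex exo face of the forming cis-fused bicycle, syn to the tertiary hydroxyl and anti to the C9 methylene. The step needs oxygen rather than arene capture of the methides, a single productive hydroxyl for each and exo selectivity: the tertiary C8 hydroxyl and the mismatched primary hydroxyl could form only three- or four-membered rings, the buffered aprotic medium disfavours attack by the second electron-rich ring, and the (2S,3S) configuration of 15 holds the C7 benzyl and C9' hydroxymethyl groups cis on ring A so that ring B closes without strain. Further dehydrogenation of the product, whose ether carbons remain para to free phenols, is held back by the near-stoichiometric charge of oxidant and the low temperature.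

**Compound list**

1 | syringaldehyde (4-hydroxy-3,5-dimethoxybenzaldehyde) | COc1cc(C=O)cc(OC)c1O | starting material
2 | 4-(benzyloxy)-3,5-dimethoxybenzaldehyde | COc1cc(C=O)cc(OC)c1OCc1ccccc1 | intermediate
3 | dimethyl succinate | COC(=O)CCC(=O)OC | starting material
4 | methyl 2-[4-(benzyloxy)-3,5-dimethoxyphenyl]-5-oxotetrahydrofuran-3-carboxylate (paraconate lactone, racemic mixture of diastereomers, not isolated) | COC(=O)C1CC(=O)OC1c1cc(OC)c(OCc2ccccc2)c(OC)c1 | intermediate
5 | (E)-4-[4-(benzyloxy)-3,5-dimethoxyphenyl]-3-(methoxycarbonyl)but-3-enoic acid | COC(=O)/C(CC(=O)O)=C/c1cc(OC)c(OCc2ccccc2)c(OC)c1 | intermediate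
6 | (R)-4-[4-(benzyloxy)-3,5-dimethoxyphenyl]-3-(methoxycarbonyl)butanoic acid | COC(=O)[C@H](Cc1cc(OC)c(OCc2ccccc2)c(OC)c1)CC(=O)O | intermediate
7 | (R)-4-[4-(benzyloxy)-3,5-dimethoxyphenyl]-3-(hydroxymethyl)butanoic acid (present as its carboxylate, not isolated) | OC[C@H](Cc1cc(OC)c(OCc2ccccc2)c(OC)c1)CC(=O)O | intermediate
8 | (R)-4-[4-(benzyloxy)-3,5-dimethoxybenzyl]dihydrofuran-2(3H)-one | O=C1OC[C@H](Cc2cc(OC)c(OCc3ccccc3)c(OC)c2)C1 | intermediate
9 | (3R,4S)-4-[4-(benzyloxy)-3,5-dimethoxybenzyl]-3-hydroxydihydrofuran-2(3H)-one (hydroxyl trans to the benzyl group) | O=C1OC[C@H](Cc2cc(OC)c(OCc3ccccc3)c(OC)c2)[C@H]1O | intermediate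
10 | (3R,4S)-3-(benzyloxy)-4-[4-(benzyloxy)-3,5-dimethoxybenzyl]dihydrofuran-2(3H)-one | O=C1OC[C@H](Cc2cc(OC)c(OCc3ccccc3)c(OC)c2)[C@H]1OCc1ccccc1 | intermediate
11 | [4-(benzyloxy)-3,5-dimethoxyphenyl]methanol | COc1cc(CO)cc(OC)c1OCc1ccccc1 | intermediate
12 | 4-(benzyloxy)-3,5-dimethoxybenzyl bromide | COc1cc(CBr)cc(OC)c1OCc1ccccc1 | intermediate
13 | (3S,4S)-3-(benzyloxy)-3,4-bis[4-(benzyloxy)-3,5-dimethoxybenzyl]dihydrofuran-2(3H)-one (benzyl groups trans, ether oxygen cis to the C4 benzyl group) | O=C1OC[C@H](Cc2cc(OC)c(OCc3ccccc3)c(OC)c2)[C@@]1(OCc1ccccc1)Cc1cc(OC)c(OCc2ccccc2)c(OC)c1 | intermediate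
14 | (2S,3S)-2-(benzyloxy)-2,3-bis[4-(benzyloxy)-3,5-dimethoxybenzyl]butane-1,4-diol | OC[C@](OCc1ccccc1)(Cc1cc(OC)c(OCc2ccccc2)c(OC)c1)[C@H](CO)Cc1cc(OC)c(OCc2ccccc2)c(OC)c1 | intermediate
15 | (2S,3S)-2,3-bis(4-hydroxy-3,5-dimethoxybenzyl)butane-1,2,4-triol | OC[C@](O)(Cc1cc(OC)c(O)c(OC)c1)[C@H](CO)Cc1cc(OC)c(O)c(OC)c1 | intermediate
16 | p-quinone methide of 15 at C7': 4-[(2S,3S)-3,4-dihydroxy-3-(4-hydroxy-3,5-dimethoxybenzyl)-2-(hydroxymethyl)butylidene]-2,6-dimethoxycyclohexa-2,5-dien-1-one (not isolated) | OC[C@](O)(Cc1cc(OC)c(O)c(OC)c1)[C@H](CO)C=C1C=C(OC)C(=O)C(OC)=C1 | intermediate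
17 | (3S,4R,5S)-3-(4-hydroxy-3,5-dimethoxybenzyl)-5-(4-hydroxy-3,5-dimethoxyphenyl)-4-(hydroxymethyl)tetrahydrofuran-3-ol (ring A closed, not isolated) | COc1cc([C@H]2OC[C@](O)(Cc3cc(OC)c(O)c(OC)c3)[C@@H]2CO)cc(OC)c1O | intermediate
18 | p-quinone methide of 17 at C7: the benzyl CH2 of 17 dehydrogenated to a 3,5-dimethoxy-4-oxocyclohexa-2,5-dien-1-ylidene methine, ring carbons configured as in 17 (not isolated) | COc1cc([C@H]2OC[C@](O)(C=C3C=C(OC)C(=O)C(OC)=C3)[C@@H]2CO)cc(OC)c1O | intermediate
19 | 8-hydroxysyringaresinol, (1S,2R,5R,6S)-2,6-bis(4-hydroxy-3,5-dimethoxyphenyl)-3,7-dioxabicyclo[3.3.0]octan-1-ol (cis-fused, both aryl groups exo) | COc1cc([C@H]2OC[C@]3(O)[C@@H](c4cc(OC)c(O)c(OC)c4)OC[C@H]23)cc(OC)c1O | target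

**Count and risks**

Total step count: 12. Longest linear sequence: 10 steps (1 → 2 → 5 → 6 → 8 → 9 → 10 → 13 → 14 → 15 → 19). Steps 7 and 8 are the two-step branch from 2 to bromide 12.

Steps most likely to fail:

1. Step 12 (Proposed new method). What may go wrong: capture of a quinone methide by the neighbouring electron-rich arene (carbon–carbon closure to an aryltetralin) instead of by the hydroxyl, continued dehydrogenation of the newly formed benzylic ethers, or weak face selectivity at C7 beside the fully substituted C8. The fallback uses known reactions: ring B is made by cyclodehydration and only ring A by a single quinone methide closure. It sets out from lactone 10, whose lithium enolate (LiN(iPr)2, THF, −78 °C) is added to aldehyde 2, again anti to the C8' benzyl group, to give the aldol lactone F1, which already carries the C7 oxygen. LiAlH4 in THF then gives the benzylic alcohol diol F2. A catalytic amount of camphorsulfonic acid in CH2Cl2 at 0 °C ionises the benzylic alcohol and lets the C9' hydroxyl close ring B to the 2-aryltetrahydrofuran F3, the acid cyclisation known for 7-hydroxy dibenzylbutanediols. Hydrogenolysis (H2, Pd(OH)2/C, EtOAc, stopped once the benzyl groups are gone) gives the phenolic tetrahydrofuran F4. One equivalent of DDQ (CH2Cl2/1,4-dioxane, NaHCO3, 0 °C) then closes ring A by the single p-hydroxybenzyl to γ-hydroxyl etherification that has precedent, and the sequence comes back to the route at 19.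

2. Step 9. What may go wrong: slow carbon–carbon bond formation at the crowded, fully substituted α-alkoxy enolate carbon, so that decomposition of the enolate (including a [1,2]-shift of the O-benzyl group) or self-condensation of the electron-rich bromide overtakes alkylation, or erosion of the anti selectivity. The fallback drops the ether and uses a doubly charged nucleophile. It sets out from hydroxy lactone 9, which with LiN(iPr)2 (2.2 equiv, THF/DMPU, −78 to −40 °C) gives the alkoxide–enolate dianion. This is C-benzylated by 12 anti to the C8' benzyl group to give the free tertiary alcohol lactone F5. LiAlH4 reduction then gives the triol bis(benzyl ether) F6, and hydrogenolysis (H2, Pd(OH)2/C) of its two aryl benzyl ethers comes back to the route at 15.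

3. Step 3. What may go wrong: incomplete enantioface discrimination, for instance through a Z-alkene contaminant or partial alkene isomerisation before reduction, which would lower the optical purity of every later compound. The fallback is a classical resolution. It sets out from 5, which is hydrogenated with an achiral catalyst that spares benzyl ethers ([Rh(cod)(dppb)]BF4, dppb being 1,4-bis(diphenylphosphino)butane, H2, MeOH) to give the racemic half-ester F7. Salt formation with (R)-1-phenylethylamine and fractional crystallisation give the ammonium salt F8 of the (R)-acid, taken from the crystals or from the mother liquor, whichever holds it. Acidification with aq HCl comes back to the route at 6.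

Further compounds
F1 | step 12 | 3-(benzyloxy)-4-[4-(benzyloxy)-3,5-dimethoxybenzyl]-3-{[4-(benzyloxy)-3,5-dimethoxyphenyl](hydroxy)methyl}dihydrofuran-2(3H)-one, ring carbons as in 13, carbinol carbon of either configuration | O=C1OC[C@H](Cc2cc(OC)c(OCc3ccccc3)c(OC)c2)[C@@]1(OCc1ccccc1)C(O)c1cc(OC)c(OCc2ccccc2)c(OC)c1
F2 | step 12 | 2-(benzyloxy)-3-[4-(benzyloxy)-3,5-dimethoxybenzyl]-2-{[4-(benzyloxy)-3,5-dimethoxyphenyl](hydroxy)methyl}butane-1,4-diol, C2 and C3 as in 14 | OC[C@](OCc1ccccc1)(C(O)c1cc(OC)c(OCc2ccccc2)c(OC)c1)[C@H](CO)Cc1cc(OC)c(OCc2ccccc2)c(OC)c1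
F3 | step 12 | [3-(benzyloxy)-4-[4-(benzyloxy)-3,5-dimethoxybenzyl]-2-[4-(benzyloxy)-3,5-dimethoxyphenyl]tetrahydrofuran-3-yl]methanol, ring B closed, aryl cis to the benzyloxy group | OC[C@]1(OCc2ccccc2)[C@@H](c2cc(OC)c(OCc3ccccc3)c(OC)c2)OC[C@@H]1Cc1cc(OC)c(OCc2ccccc2)c(OC)c1
F4 | step 12 | 4-(4-hydroxy-3,5-dimethoxybenzyl)-2-(4-hydroxy-3,5-dimethoxyphenyl)-3-(hydroxymethyl)tetrahydrofuran-3-ol, configured as F3 | OC[C@]1(O)[C@@H](c2cc(OC)c(O)c(OC)c2)OC[C@@H]1Cc1cc(OC)c(O)c(OC)c1
F5 | step 9 | (3S,4S)-3,4-bis[4-(benzyloxy)-3,5-dimethoxybenzyl]-3-hydroxydihydrofuran-2(3H)-one | O=C1OC[C@H](Cc2cc(OC)c(OCc3ccccc3)c(OC)c2)[C@@]1(O)Cc1cc(OC)c(OCc2ccccc2)c(OC)c1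
F6 | step 9 | (2S,3S)-2,3-bis[4-(benzyloxy)-3,5-dimethoxybenzyl]butane-1,2,4-triol | OC[C@](O)(Cc1cc(OC)c(OCc2ccccc2)c(OC)c1)[C@H](CO)Cc1cc(OC)c(OCc2ccccc2)c(OC)c1
F7 | step 3 | racemic 4-[4-(benzyloxy)-3,5-dimethoxyphenyl]-3-(methoxycarbonyl)butanoic acid | COC(=O)C(Cc1cc(OC)c(OCc2ccccc2)c(OC)c1)CC(=O)O
F8 | step 3 | (R)-1-phenylethylammonium (R)-4-[4-(benzyloxy)-3,5-dimethoxyphenyl]-3-(methoxycarbonyl)butanoate | COC(=O)[C@H](Cc1cc(OC)c(OCc2ccccc2)c(OC)c1)CC(=O)[O-].C[C@@H]([NH3+])c1ccccc1
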